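**Retrosynthetic overview**
1. The target comes from a last step that removes a C10' phenylsulfonyl group and an O-allyl group with Pd/hydride; the C9'–C10' bond is made from lithiated prenyl phenyl sulfone and the 8',9'-epoxide 16.
2. The anti-(7'S,8'R)-diol comes from Sharpless epoxidation of the terminal E-allylic alcohol 11 (Riley oxidation of the chain end), one invertive opening at C7', then tosylate-to-epoxide closure.
3. Chromanol 9 comes from the 1-oxaspiro[4.5]deca-6,9-dien-8-one 8, this from para-alkylphenol 7, this from (S)-nerolidol 4 and 4-bromo-3-methylphenol 5; 4 comes from (E,E)-farnesol 1, which supplies C2 and the 3'E-alkene.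
4. Ring order: the benzene ring is bought; the oxolane ring O1–C2–C3–C4–C5 is spiro-fused to a cyclohexadienone (step 4); this five-membered ring is then enlarged to the dihydropyran O1–C2–C3–C4–C4a–C8a while the carbocycle re-aromatises (step 5).
5. Enabling feature: in 8 the spiro carbon C5 carries both ring oxygen O1 and C4H2 and lies between the β-carbons C6(–CH3) and C10(–H) of the cross-conjugated dienone C6=C7–C8(=O)–C9=C10. When C4 shifts to C10, the cation left on C5 is stabilised by O1 and H-10 can be lost.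

Key step: step 5

Remark: the SMILES is read as (2S,3'E,7'S,8'R), with primed locants counting the side chain from the carbon on C2 (C1') to C12'; the 7',8'-diol is the anti adduct of an E-alkene, so it is made by epoxidation plus one invertive opening, not by syn-dihydroxylation.

**Route**

Step 1
Reactants: 1 (2E,6E)-farnesol
Product: 2 (2S,3S)-2,3-epoxyfarnesol
Conditions: Ti(OiPr)4 (10 mol %), L-(+)-DET (12 mol %), t-BuOOH (2 equiv, anhydrous), 4 Å MS, CH2Cl2, −20 °C
Reagents that add atoms: tert-butyl hydroperoxide, CC(C)(C)OO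
Why: Katsuki–Sharpless asymmetric epoxidation of an E-allylic alcohol; the L-(+)-tartrate ligand should deliver oxygen to the face that gives (2S,3S), which fixes the later C2 of the chroman.

Step 2
Reactants: 2 (2S,3S)-2,3-epoxyfarnesol
Product: 4 (3S,6E)-nerolidol, via epoxy iodide 3 (not isolated)
Conditions: PPh3, imidazole, I2, THF, 0 °C; then Zn dust, EtOH, 40 °C (one flask)
Reagents that add atoms: none
Why: Appel-type iodination followed by zinc-induced reductive β-elimination of the epoxy iodide opens the oxirane to the tertiary allylic alcohol; the C3–O bond is never broken, so the configuration (3S) is kept.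

Step 3
Reactants: 4 (3S,6E)-nerolidol; 5 4-bromo-3-methylphenol
Product: 7 4-[(3S,6E)-3-hydroxy-3,7,11-trimethyldodeca-6,10-dien-1-yl]-3-methylphenol, via B-alkyl-9-BBN 6 (not isolated)
Conditions: 9-BBN (2.2 equiv), THF, 0 °C → rt; then 5, Pd(OAc)2 (5 mol %), SPhos (10 mol %), aq. K3PO4, THF, 65 °C
Reagents that add atoms: none
Why: 9-BBN should hydroborate only the monosubstituted vinyl group (anti-Markovnikov), and the B-alkyl Suzuki–Miyaura coupling joins that carbon to the aryl carbon para to OH; the carbinol centre is untouched.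

Step 4
Reactants: 7 4-[(3S,6E)-3-hydroxy-3,7,11-trimethyldodeca-6,10-dien-1-yl]-3-methylphenol
Product: 8 (2S)-2-[(3E)-4,8-dimethylnona-3,7-dien-1-yl]-2,6-dimethyl-1-oxaspiro[4.5]deca-6,9-dien-8-one (both C5 epimers)
Conditions: PhI(OAc)2 (1.1 equiv), (CF3)2CHOH–CH2Cl2 (1:4), 0 °C
Reagents that add atoms: none
Why: hypervalent-iodine oxidative dearomatisation of a para-alkylphenol with capture of the ipso carbon by the tertiary hydroxyl (5-exo spiro-etherification); the new spiro centre forms unselectively, which is harmless because it becomes aromatic in step 5.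

Step 5
Reactants: 8 spirodienone (both C5 epimers)
Product: 9 (2S)-2-[(3E)-4,8-dimethylnona-3,7-dien-1-yl]-2,8-dimethyl-3,4-dihydro-2H-chromen-6-ol
Conditions: BF3·OEt2 (0.3 equiv), CH2Cl2, −40 → 0 °C; Et3N quench
Reagents that add atoms: none
Why: BF3 binds the dienone oxygen of 8; C4 (the oxolane CH2) then shifts from spiro-C5 to the unsubstituted neighbour C10, the charge left at C5 being an oxocarbenium ion stabilised by O1, and loss of H-10 re-aromatises the ring to the chroman-6-ol. This is a dienone–phenol rearrangement of a 4-alkoxy-4-alkylcyclohexadienone (quinol-ether type), the closest precedent being the acid-induced conversion of 1-oxaspiro[4.5]deca-6,9-dien-8-ones into chroman-6-ols. No ring is closed from a chain: the six-membered O1–C2–C3–C4–C4a–C8a ring grows out of the five-membered O1–C2–C3–C4–C5 oxolane by a suprafacial 1,2-alkyl shift, while the carbocycle returns to a benzene ring. No stereocentre is made: C2 keeps all four bonds and stays S, and spiro-C5 becomes sp2, so both epimers of 8 converge. The selectivities needed are: carbon rather than oxygen migration (only the C-shift leaves an O-stabilised cation); C10 rather than the methyl-bearing C6 as terminus (a shift to C6 gives a cation that cannot lose a proton and should revert, and C10 is the less hindered terminus); and survival of the two trisubstituted alkenes (sub-stoichiometric Lewis acid, low temperature, no protic acid added).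

Step 6
Reactants: 9 chroman-6-ol
Product: 10 (2S)-6-(allyloxy)-2-[(3E)-4,8-dimethylnona-3,7-dien-1-yl]-2,8-dimethylchromane
Conditions: allyl bromide, K2CO3, acetone, 50 °C (argon)
Reagents that add atoms: allyl bromide, C=CCBr
Why: Williamson etherification of the phenol; the allyl ether should survive the oxidations and the carbanion step and is cleaved by the Pd/hydride conditions of the last step.

Step 7
Reactants: 10 allyl ether
Product: 11 (2E,6E)-9-[(2S)-6-(allyloxy)-2,8-dimethylchroman-2-yl]-2,6-dimethylnona-2,6-dien-1-ol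
Conditions: SeO2 (0.3 equiv), t-BuOOH (3 equiv), salicylic acid (10 mol %), CH2Cl2, 0 °C → rt, stopped at partial conversion (10 recycled)
Reagents that add atoms: selenium dioxide (catalytic oxygen carrier), O=[Se]=O; tert-butyl hydroperoxide, CC(C)(C)OO
Why: Riley allylic oxidation (ene reaction, then [2,3]-shift) should attack the E-methyl of the terminal isopropylidene group, the most accessible trisubstituted alkene, and gives the E-allylic alcohol.

Step 8
Reactants: 11 terminal E-allylic alcohol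
Product: 12 [(2R,3R)-3-{(3E)-6-[(2S)-6-(allyloxy)-2,8-dimethylchroman-2-yl]-3-methylhex-3-en-1-yl}-2-methyloxiran-2-yl]methanol (7'R,8'R-epoxide)
Conditions: Ti(OiPr)4 (0.2 equiv), D-(−)-DET (0.25 equiv), t-BuOOH (2 equiv), 4 Å MS, CH2Cl2, −25 °C
Reagents that add atoms: tert-butyl hydroperoxide, CC(C)(C)OO
Why: Katsuki–Sharpless epoxidation acts only on the allylic-alcohol alkene; the D-(−)-tartrate ligand sets (7'R,8'R) under reagent control.

Step 9
Reactants: 12 (7'R,8'R)-epoxy alcohol
Product: 14 (2R,3S,6E)-9-[(2S)-6-(allyloxy)-2,8-dimethylchroman-2-yl]-2,6-dimethylnon-6-ene-1,2,3-triol, via 7'-benzoate 13 (not isolated)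
Conditions: Ti(OiPr)4 (1.5 equiv), PhCO2H (2 equiv), CH2Cl2, rt; tartaric acid work-up; then K2CO3, MeOH, rt
Reagents that add atoms: benzoic acid, O=C(O)c1ccccc1
Why: Ti(OiPr)4-mediated C-3-selective opening of a 2,3-epoxy alcohol: benzoate attacks C7' with inversion (7'R → 7'S) while C8' keeps its C–O bond (8'R), giving the anti diol; methanolysis then removes the benzoyl group.

Step 10
Reactants: 14 (7'S,8'R)-triol
Product: 16 (1S,4E)-7-[(2S)-6-(allyloxy)-2,8-dimethylchroman-2-yl]-4-methyl-1-[(2R)-2-methyloxiran-2-yl]hept-4-en-1-ol, via primary tosylate 15 (not isolated)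
Conditions: TsCl (1.1 equiv), Et3N, Bu2SnO (5 mol %), CH2Cl2, 0 °C; then DBU, rt
Reagents that add atoms: none
Why: tin-catalysed selective sulfonylation of the primary hydroxyl, then 3-exo-tet displacement by the tertiary hydroxyl (intramolecular Williamson reaction); no bond to C7' or C8' is broken, so both centres are retained.

Step 11
Reactants: 16 8',9'-epoxide; 17 prenyl phenyl sulfone
Product: 19 (3E,7S,8R)-1-[(2S)-6-(allyloxy)-2,8-dimethylchroman-2-yl]-4,8,12-trimethyl-10-(phenylsulfonyl)trideca-3,11-diene-7,8-diol (C10 epimers), via lithiated sulfone 18 (not isolated)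
Conditions: 17 (3 equiv), n-BuLi (3 equiv), THF–DMPU, −78 °C; then 16, −78 °C → rt; aq. NH4Cl
Reagents that add atoms: none
Why: the sulfonyl-stabilised allyl anion attacks through its α-carbon at the unsubstituted CH2 of the 2,2-disubstituted epoxide (SN2 epoxide opening) and forms the C9'–C10' bond; the new sulfone-bearing centre is unselective and is erased in step 12.

Step 12
Reactants: 19 hydroxy sulfone
Product: 20 target, (3E,7S,8R)-1-[(2S)-6-hydroxy-2,8-dimethyl-3,4-dihydro-2H-chromen-2-yl]-4,8,12-trimethyltrideca-3,11-diene-7,8-diol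
Conditions: PdCl2(dppp) (10 mol %), LiBHEt3 (8 equiv), THF, 0 °C → rt
Reagents that add atoms: none
Why: Pd(0)-catalysed hydride displacement of the allylic sulfone through a π-allyl complex, with hydride going to the less substituted terminus C10' so that the trisubstituted 11',12'-alkene is kept; in the same pot the aryl allyl ether is cleaved by Pd/hydride de-allylation.

**Compound list**
1 | (2E,6E)-farnesol, (2E,6E)-3,7,11-trimethyldodeca-2,6,10-trien-1-ol | CC(C)=CCC/C(C)=C/CC/C(C)=C/CO | starting material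
2 | (2S,3S)-2,3-epoxyfarnesol, [(2S,3S)-3-[(3E)-4,8-dimethylnona-3,7-dien-1-yl]-3-methyloxiran-2-yl]methanol | OC[C@@H]1O[C@@]1(C)CC/C=C(\C)CCC=C(C)C | intermediate
3 | epoxy iodide, (2R,3S)-3-[(3E)-4,8-dimethylnona-3,7-dien-1-yl]-2-(iodomethyl)-3-methyloxirane (not isolated) | IC[C@@H]1O[C@@]1(C)CC/C=C(\C)CCC=C(C)C | intermediate
4 | (3S,6E)-nerolidol, (3S,6E)-3,7,11-trimethyldodeca-1,6,10-trien-3-ol | CC(C)=CCC/C(C)=C/CC[C@](C)(O)C=C | intermediate
5 | 4-bromo-3-methylphenol | Cc1cc(O)ccc1Br | starting material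
6 | B-alkyl-9-BBN, 9-[(3R,6E)-3-hydroxy-3,7,11-trimethyldodeca-6,10-dien-1-yl]-9-borabicyclo[3.3.1]nonane (not isolated) | CC(C)=CCC/C(C)=C/CC[C@](C)(O)CCB1C2CCCC1CCC2 | intermediate
7 | 4-[(3S,6E)-3-hydroxy-3,7,11-trimethyldodeca-6,10-dien-1-yl]-3-methylphenol | CC(C)=CCC/C(C)=C/CC[C@](C)(O)CCc1ccc(O)cc1C | intermediate
8 | (2S)-2-[(3E)-4,8-dimethylnona-3,7-dien-1-yl]-2,6-dimethyl-1-oxaspiro[4.5]deca-6,9-dien-8-one (both C5 epimers) | CC(C)=CCC/C(C)=C/CC[C@@]1(C)CCC2(O1)C=CC(=O)C=C2C | intermediate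
9 | (2S)-2-[(3E)-4,8-dimethylnona-3,7-dien-1-yl]-2,8-dimethyl-3,4-dihydro-2H-chromen-6-ol | CC(C)=CCC/C(C)=C/CC[C@@]1(C)CCc2cc(O)cc(C)c2O1 | intermediate
10 | (2S)-6-(allyloxy)-2-[(3E)-4,8-dimethylnona-3,7-dien-1-yl]-2,8-dimethylchromane | CC(C)=CCC/C(C)=C/CC[C@@]1(C)CCc2cc(OCC=C)cc(C)c2O1 | intermediate
11 | (2E,6E)-9-[(2S)-6-(allyloxy)-2,8-dimethylchroman-2-yl]-2,6-dimethylnona-2,6-dien-1-ol | OC/C(C)=C/CC/C(C)=C/CC[C@@]1(C)CCc2cc(OCC=C)cc(C)c2O1 | intermediate
12 | [(2R,3R)-3-{(3E)-6-[(2S)-6-(allyloxy)-2,8-dimethylchroman-2-yl]-3-methylhex-3-en-1-yl}-2-methyloxiran-2-yl]methanol | OC[C@@]3(C)O[C@@H]3CC/C(C)=C/CC[C@@]1(C)CCc2cc(OCC=C)cc(C)c2O1 | intermediate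
13 | (2R,3S,6E)-9-[(2S)-6-(allyloxy)-2,8-dimethylchroman-2-yl]-1,2-dihydroxy-2,6-dimethylnon-6-en-3-yl benzoate (not isolated) | OC[C@@](C)(O)[C@@H](OC(=O)c3ccccc3)CC/C(C)=C/CC[C@@]1(C)CCc2cc(OCC=C)cc(C)c2O1 | intermediate
14 | (2R,3S,6E)-9-[(2S)-6-(allyloxy)-2,8-dimethylchroman-2-yl]-2,6-dimethylnon-6-ene-1,2,3-triol | OC[C@@](C)(O)[C@@H](O)CC/C(C)=C/CC[C@@]1(C)CCc2cc(OCC=C)cc(C)c2O1 | intermediate
15 | 1-O-(p-toluenesulfonyl) derivative of triol 14 (primary tosylate, not isolated) | Cc3ccc(cc3)S(=O)(=O)OC[C@@](C)(O)[C@@H](O)CC/C(C)=C/CC[C@@]1(C)CCc2cc(OCC=C)cc(C)c2O1 | intermediate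
16 | (1S,4E)-7-[(2S)-6-(allyloxy)-2,8-dimethylchroman-2-yl]-4-methyl-1-[(2R)-2-methyloxiran-2-yl]hept-4-en-1-ol | C3O[C@@]3(C)[C@@H](O)CC/C(C)=C/CC[C@@]1(C)CCc2cc(OCC=C)cc(C)c2O1 | intermediate
17 | prenyl phenyl sulfone, [(3-methylbut-2-en-1-yl)sulfonyl]benzene | CC(C)=CCS(=O)(=O)c1ccccc1 | starting material
18 | 1-lithio-3-methylbut-2-enyl phenyl sulfone (not isolated) | CC(C)=C[CH-]S(=O)(=O)c1ccccc1.[Li+] | intermediate
19 | (3E,7S,8R)-1-[(2S)-6-(allyloxy)-2,8-dimethylchroman-2-yl]-4,8,12-trimethyl-10-(phenylsulfonyl)trideca-3,11-diene-7,8-diol (C10 epimers) | CC(C)=CC(S(=O)(=O)c3ccccc3)C[C@@](C)(O)[C@@H](O)CC/C(C)=C/CC[C@@]1(C)CCc2cc(OCC=C)cc(C)c2O1 | intermediate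
20 | (3E,7S,8R)-1-[(2S)-6-hydroxy-2,8-dimethyl-3,4-dihydro-2H-chromen-2-yl]-4,8,12-trimethyltrideca-3,11-diene-7,8-diol | CC(C)=CCC[C@@](C)(O)[C@@H](O)CC/C(C)=C/CC[C@@]1(C)CCc2cc(O)cc(C)c2O1 | target

**Totals and risks**
Total step count: 12. Longest linear sequence: 12 steps (1 → 20).

Steps most likely to fail:

(a) Step 5. The migrating CH2 may shift towards the methyl-bearing dienone carbon instead of the unsubstituted one, or the acid may protonate the trisubstituted alkenes and start cation–olefin cyclisation of the chain. The fallback avoids the rearrangement and makes the aryl–O bond by cross-coupling.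
- It sets out from nerolidol 4, used as its borane 6.
- B-alkyl Suzuki–Miyaura coupling with commercial 2-bromo-4-methoxy-6-methylphenol should give the ortho-alkylated phenol F1.
- Selective triflation of the phenol (PhNTf2, K2CO3) should give the aryl triflate F2.
- Intramolecular Pd-catalysed C–O coupling with the tertiary alkoxide (Buchwald–Hartwig etherification: Pd(OAc)2, bulky di-tert-butyl biaryl phosphine, Cs2CO3, toluene, 80 °C) should close the pyran ring to the 6-methoxychroman F3 without touching the C2–O bond, so C2 is retained.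
- Thiolate demethylation (NaSEt, DMF, 120 °C) returns to the route at 9.

(b) Step 7. Over-oxidation to the enal, competing oxidation at the internal allylic CH2 groups and incomplete conversion may leave little of the terminal alcohol. The fallback builds the same alcohol by cleavage and olefination.
- It sets out from 10.
- Terminal-selective bromohydrin formation at the isopropylidene end (NBS, THF–H2O, 0 °C) should give the bromohydrin F4.
- K2CO3 in MeOH closes it to the terminal epoxide F5.
- Periodic acid in aqueous THF cleaves F5 to the aldehyde F6.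
- Wittig reaction with the stabilised ylide Ph3P=C(CH3)CO2Et should give the E-enoate F7.
- DIBAL-H at −78 °C reduces F7 and returns to the route at 11.

(c) Step 9. Loss of regioselectivity in the epoxide opening (attack at the tertiary C8' instead of C7') would erode the configuration of the diol, and the benzoate may migrate. The fallback inverts the other centre by intramolecular delivery, so the regiochemistry is fixed by ring size.
- It sets out from 11.
- Sharpless epoxidation with the enantiomeric ligand L-(+)-DET should give the (7'S,8'S)-epoxy alcohol F8.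
- PhNCO in pyridine gives the N-phenylcarbamate F9.
- BF3·OEt2 at −20 °C followed by aqueous acid should deliver the carbamate oxygen in a 5-exo attack at C8' with inversion, giving the 8',9'-cyclic carbonate F10 with the 7'-hydroxyl free.
- K2CO3 in MeOH removes the carbonate and returns to the route at triol 14.

Further compounds
F1 | step 5 | 2-[(3S,6E)-3-hydroxy-3,7,11-trimethyldodeca-6,10-dien-1-yl]-4-methoxy-6-methylphenol | CC(C)=CCC/C(C)=C/CC[C@](C)(O)CCc1cc(OC)cc(C)c1O
F2 | step 5 | 2-[(3S,6E)-3-hydroxy-3,7,11-trimethyldodeca-6,10-dien-1-yl]-4-methoxy-6-methylphenyl trifluoromethanesulfonate | CC(C)=CCC/C(C)=C/CC[C@](C)(O)CCc1cc(OC)cc(C)c1OS(=O)(=O)C(F)(F)F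
F3 | step 5 | (2S)-2-[(3E)-4,8-dimethylnona-3,7-dien-1-yl]-6-methoxy-2,8-dimethylchromane | CC(C)=CCC/C(C)=C/CC[C@@]1(C)CCc2cc(OC)cc(C)c2O1
F4 | step 7 | (6E)-9-[(2S)-6-(allyloxy)-2,8-dimethylchroman-2-yl]-3-bromo-2,6-dimethylnon-6-en-2-ol (C3 epimers) | CC(C)(O)C(Br)CC/C(C)=C/CC[C@@]1(C)CCc2cc(OCC=C)cc(C)c2O1
F5 | step 7 | (2S)-6-(allyloxy)-2-[(3E)-6-(3,3-dimethyloxiran-2-yl)-4-methylhex-3-en-1-yl]-2,8-dimethylchromane (oxirane epimers) | CC1(C)OC1CC/C(C)=C/CC[C@@]2(C)CCc3cc(OCC=C)cc(C)c3O2
F6 | step 7 | (4E)-7-[(2S)-6-(allyloxy)-2,8-dimethylchroman-2-yl]-4-methylhept-4-enal | O=CCC/C(C)=C/CC[C@@]1(C)CCc2cc(OCC=C)cc(C)c2O1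
F7 | step 7 | ethyl (2E,6E)-9-[(2S)-6-(allyloxy)-2,8-dimethylchroman-2-yl]-2,6-dimethylnona-2,6-dienoate | CCOC(=O)/C(C)=C/CC/C(C)=C/CC[C@@]1(C)CCc2cc(OCC=C)cc(C)c2O1
F8 | step 9 | [(2S,3S)-3-{(3E)-6-[(2S)-6-(allyloxy)-2,8-dimethylchroman-2-yl]-3-methylhex-3-en-1-yl}-2-methyloxiran-2-yl]methanol | OC[C@]3(C)O[C@H]3CC/C(C)=C/CC[C@@]1(C)CCc2cc(OCC=C)cc(C)c2O1
F9 | step 9 | N-phenylcarbamate of F8 | O=C(Nc4ccccc4)OC[C@]3(C)O[C@H]3CC/C(C)=C/CC[C@@]1(C)CCc2cc(OCC=C)cc(C)c2O1
F10 | step 9 | (4R)-4-{(1S,4E)-7-[(2S)-6-(allyloxy)-2,8-dimethylchroman-2-yl]-1-hydroxy-4-methylhept-4-en-1-yl}-4-methyl-1,3-dioxolan-2-one | O=C1OC[C@@](C)(O1)[C@@H](O)CC/C(C)=C/CC[C@@]2(C)CCc3cc(OCC=C)cc(C)c3O2
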